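Retrosynthesis (daucane numbering): the two angelate C–O bonds and the O-2 silyl ether go first; the oxirane is traced to the C8=C9 alkene, which is cut by ring-closing metathesis; C4–isopropyl is cut back to a C4 ketone.
What remains is a cyclopentanone whose C4 carbonyl is flanked by C3 and C5 and has oxygen 1,3 on both sides (O-2 through C3, O-6 through C5). It is cut at C1–C5 and C2–C3 at once into a (Z)-aldehyde enol silyl ether (C1=C2) and the enol silane of a trans-α,β-epoxy ketone (C3–C4–C5, whose oxirane oxygen becomes O-6).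
Forward: two five-step fragments (C10–C1 by alkynylation of acrolein, C1–methyl by carbomagnesiation; C6–C7 by acetylide allylation) → five-membered ring C1–C5 (step 11) → isopropyl at C4 → seven-membered ring by metathesis (step 14) → oxirane → esters.
Stereochemistry: C10 from a catalytic asymmetric alkynylation; C5 and C6 from a Sharpless epoxidation (C5 with inversion in step 11); C1 and C2 from the C10 centre and the Z enol ether geometry in step 11; C4 by addition anti to the ring substituents; C8/C9 by hydroxyl-directed epoxidation.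

Key step: step 11

Remark: carbons are numbered as in daucane (C1 quaternary ring-fusion carbon, C2 CHOH, C4 C(OH)iPr, C5 ring-fusion CH, C6 and C10 ester carbons, C8 methyl-bearing). ProPhenol denotes the ligand 2,6-bis{[(2R)-2-(hydroxydiphenylmethyl)pyrrolidin-1-yl]methyl}-4-methylphenol; its (R,R) form is assumed to give the (S)-carbinol in step 1, otherwise its mirror image is used.

Step 1
Reactants: 1 acrolein; 2 ethynyltrimethylsilane
Product: 4 (3S)-5-(trimethylsilyl)pent-1-en-4-yn-3-ol, via zinc acetylide 3 (not isolated)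
Conditions: 2, Me2Zn, (R,R)-ProPhenol ligand (10 mol%), Ph3P=O (20 mol%), toluene, 0 °C; then 1; aq. NH4Cl
Reagents that add atoms: none
Why: Catalytic asymmetric alkynylation of an enal: the zinc acetylide adds 1,2 to the aldehyde inside the chiral pocket of the dinuclear zinc alkoxide formed from Me2Zn and the ligand, which should set the C10 carbinol as S.

Step 2
Reactants: 4 (3S)-5-(trimethylsilyl)pent-1-en-4-yn-3-ol
Product: 5 (3S)-pent-1-en-4-yn-3-ol
Conditions: K2CO3 (cat.), MeOH, 0 °C
Reagents that add atoms: none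
Why: Base-catalysed methanolysis of the C(sp)–Si bond frees the terminal alkyne without touching the carbinol centre.

Step 3
Reactants: 5 (3S)-pent-1-en-4-yn-3-ol
Product: 7 (1Z,3S)-1-iodo-2-methylpenta-1,4-dien-3-ol, via alkenylmagnesium alkoxide 6 (not isolated)
Conditions: MeMgBr (3 equiv), CuI (10 mol%), THF, −20 °C → rt; then I2, −78 → 0 °C
Reagents that add atoms: methylmagnesium bromide C[Mg]Br; iodine II
Why: Copper-catalysed anti-carbomagnesiation of the propargylic magnesium alkoxide puts methyl on the internal carbon and magnesium on the terminal carbon cis to the carbinol (five-membered chelate), and iodinolysis with retention should give the Z vinyl iodide.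

Step 4
Reactants: 7 (1Z,3S)-1-iodo-2-methylpenta-1,4-dien-3-ol
Product: 8 triethyl{[(1Z,3S)-1-iodo-2-methylpenta-1,4-dien-3-yl]oxy}silane
Conditions: Et3SiCl, imidazole, CH2Cl2, 0 °C
Reagents that add atoms: chlorotriethylsilane CC[Si](Cl)(CC)CC
Why: Standard silylation of the secondary allylic alcohol gives the acid-labile ether that is later removed in the presence of the tert-butyldimethylsilyl ether.

Step 5
Reactants: 8 triethyl{[(1Z,3S)-1-iodo-2-methylpenta-1,4-dien-3-yl]oxy}silane
Product: 11 tert-butyldimethyl{[(1Z,3S)-2-methyl-3-(triethylsilyloxy)penta-1,4-dien-1-yl]oxy}silane, via vinyllithium 9 (not isolated), via lithium enolate 10 (not isolated)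
Conditions: t-BuLi (2 equiv), Et2O, −78 °C; t-BuOOLi (from t-BuOOH and n-BuLi), THF, −78 °C; t-BuMe2SiCl, HMPA, −78 → 0 °C
Reagents that add atoms: lithium tert-butyl peroxide CC(C)(C)OO[Li]; tert-butylchlorodimethylsilane CC(C)(C)[Si](C)(C)Cl
Why: Iodine–lithium exchange, electrophilic oxygenation of the vinyllithium by the lithium peroxide with retention of configuration and O-silylation of the aldehyde enolate should deliver the Z silyl enol ether (O-2 cis to C10) stereospecifically.

Step 6
Reactants: 12 (2R)-but-3-yn-2-ol; 13 3-bromo-2-methylprop-1-ene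
Product: 14 (2R)-6-methylhept-6-en-3-yn-2-ol
Conditions: CuI (10 mol%), K2CO3, DMF, rt
Reagents that add atoms: none
Why: Copper-catalysed allylation of the terminal acetylide (SN2 at the primary allylic bromide) forms C6–C7 and leaves the carbinol centre untouched.

Step 7
Reactants: 14 (2R)-6-methylhept-6-en-3-yn-2-ol
Product: 15 (2R,3E)-6-methylhepta-3,6-dien-2-ol
Conditions: NaAlH2(OCH2CH2OMe)2, THF, 0 °C → rt
Reagents that add atoms: none
Why: Hydroxyl-directed trans-hydroalumination of the propargylic alcohol followed by protonolysis should give the E allylic alcohol only.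

Step 8
Reactants: 15 (2R,3E)-6-methylhepta-3,6-dien-2-ol
Product: 16 (1R)-1-[(2R,3R)-3-(2-methylprop-2-en-1-yl)oxiran-2-yl]ethan-1-ol
Conditions: Ti(OiPr)4 (10 mol%), D-(−)-diisopropyl tartrate (12 mol%), t-BuOOH, 4 Å molecular sieves, CH2Cl2, −20 °C
Reagents that add atoms: tert-butyl hydroperoxide CC(C)(C)OO
Why: Sharpless asymmetric epoxidation in the matched sense, in which the D-tartrate and the (R)-carbinol select the same alkene face (erythro epoxy alcohol), sets C5 and C6 and leaves the isolated 1,1-disubstituted alkene alone.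

Step 9
Reactants: 16 (1R)-1-[(2R,3R)-3-(2-methylprop-2-en-1-yl)oxiran-2-yl]ethan-1-ol
Product: 17 1-[(2S,3R)-3-(2-methylprop-2-en-1-yl)oxiran-2-yl]ethan-1-one
Conditions: Dess–Martin periodinane, pyridine, CH2Cl2, 0 °C → rt
Reagents that add atoms: none
Why: Buffered Dess–Martin oxidation gives the α,β-epoxy methyl ketone without opening or epimerising the oxirane.

Step 10
Reactants: 17 1-[(2S,3R)-3-(2-methylprop-2-en-1-yl)oxiran-2-yl]ethan-1-one
Product: 19 triethyl({1-[(2S,3R)-3-(2-methylprop-2-en-1-yl)oxiran-2-yl]ethenyl}oxy)silane, via lithium enolate 18 (not isolated)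
Conditions: LiN(i-Pr)2, THF, −78 °C; then Et3SiCl, −78 → 0 °C
Reagents that add atoms: chlorotriethylsilane CC[Si](Cl)(CC)CC
Why: Kinetic deprotonation at the methyl group, the only position that can enolise without opening the oxirane, and O-silylation give the epoxy enolsilane.

Step 11
Reactants: 11 tert-butyldimethyl{[(1Z,3S)-2-methyl-3-(triethylsilyloxy)penta-1,4-dien-1-yl]oxy}silane; 19 triethyl({1-[(2S,3R)-3-(2-methylprop-2-en-1-yl)oxiran-2-yl]ethenyl}oxy)silane
Product: 20 (2R,3R,4S)-4-(tert-butyldimethylsilyloxy)-3-methyl-2-[(1R)-3-methyl-1-(triethylsilyloxy)but-3-en-1-yl]-3-[(1S)-1-(triethylsilyloxy)prop-2-en-1-yl]cyclopentan-1-one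
Conditions: Et3SiOTf (0.2 equiv), 2,6-di-tert-butylpyridine (0.2 equiv), 11 (1.3 equiv), CH2Cl2, −78 °C; Et3N quench
Reagents that add atoms: none
Why: Proposed new method: Et3SiOTf silylates the oxirane oxygen of 19, the nucleophilic carbon C1 of enol ether 11 opens the allylic C5–O bond from the rear (SN2-like within the 2-siloxyallyl unit) and the oxocarbenium carbon C2 that develops is captured by the enol silane carbon C3 before bond rotation, the Et3Si+ released from O-4 carrying the chain to the next oxirane, so that C1–C5 and C2–C3 form in one operation. The closest known reactions are the silyl triflate-catalysed (4+3) cycloadditions of epoxy enolsilanes with dienes and the (3+2) cycloadditions of 2-siloxyallyl cations with alkenes and enol ethers to cyclopentanones, and enol ether 11 is a stronger π-nucleophile than the dienes used there. The cyclopentanone ring (C1–C5) closes by an intermolecular C1–C5 bond followed by a 5-(enolendo)-exo-trig attack of C3 on C2, acceptable here because the three-carbon unit behaves as an allyl cation adding suprafacially across the C1=C2 π bond. C5 is set by inversion at the oxirane carbon and C6 is carried over from the oxirane; C1 is set by attack on the enol ether face opposite the C10 silyloxy group in the conformer with H-10 eclipsing C1=C2 (allylic 1,3-strain with the cis silyloxy group on C2); C2 follows from the Z geometry because both bonds form on the same face of the alkene. The step needs C1 to bond to C5 and not to C3, which the oxirane carbon as the only electrophilic site and the polarity of the enol ether secure, and it needs C- and not O-closure, which the silyl cap on the enol oxygen secures.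

Step 12
Reactants: 20 (2R,3R,4S)-4-(tert-butyldimethylsilyloxy)-3-methyl-2-[(1R)-3-methyl-1-(triethylsilyloxy)but-3-en-1-yl]-3-[(1S)-1-(triethylsilyloxy)prop-2-en-1-yl]cyclopentan-1-one
Product: 21 (1S,2R,3R,4S)-4-(tert-butyldimethylsilyloxy)-3-methyl-2-[(1R)-3-methyl-1-(triethylsilyloxy)but-3-en-1-yl]-1-(propan-2-yl)-3-[(1S)-1-(triethylsilyloxy)prop-2-en-1-yl]cyclopentan-1-ol
Conditions: i-PrMgCl, CeCl3, THF, −78 °C
Reagents that add atoms: isopropylmagnesium chloride CC(C)[Mg]Cl
Why: Organocerium 1,2-addition (low basicity, so no enolisation or β-elimination of the two β-silyloxy groups) should occur on the ketone face anti to the C5 side chain, the C2 silyloxy group and the C10 side chain, setting C4 with OH cis to O-2.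

Step 13
Reactants: 21 (1S,2R,3R,4S)-4-(tert-butyldimethylsilyloxy)-3-methyl-2-[(1R)-3-methyl-1-(triethylsilyloxy)but-3-en-1-yl]-1-(propan-2-yl)-3-[(1S)-1-(triethylsilyloxy)prop-2-en-1-yl]cyclopentan-1-ol
Product: 22 triol (21 with both triethylsilyl groups replaced by H)
Conditions: PPTS (cat.), MeOH/CH2Cl2, 0 °C → rt
Reagents that add atoms: none
Why: Acid-catalysed methanolysis removes the two triethylsilyl ethers far faster than the hindered tert-butyldimethylsilyl ether at O-2.

Step 14
Reactants: 22 triol (21 with both triethylsilyl groups replaced by H)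
Product: 23 2-(tert-butyldimethylsilyloxy)dauc-8-ene-4,6,10-triol (cis-fused; configured as the target)
Conditions: second-generation Grubbs catalyst (H2IMes)(PCy3)Cl2Ru=CHPh (10 mol%), CH2Cl2, 40 °C
Reagents that add atoms: none
Why: Ring-closing metathesis between the vinyl group on C10 and the 1,1-disubstituted alkene on C7, held cis on the cyclopentane, should close the seven-membered ring and give the trisubstituted ring alkene C8=C9.

Step 15
Reactants: 23 2-(tert-butyldimethylsilyloxy)dauc-8-ene-4,6,10-triol (cis-fused; configured as the target)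
Product: 24 8,9-epoxide of 23 (oxirane oxygen on the face of O-6 and O-10)
Conditions: VO(acac)2 (5 mol%), t-BuOOH, CH2Cl2, 0 °C
Reagents that add atoms: tert-butyl hydroperoxide CC(C)(C)OO
Why: Hydroxyl-directed epoxidation, in which the vanadium peroxide bound to the allylic C10 hydroxyl (the homoallylic C6 hydroxyl lies on the same face) delivers oxygen syn to these groups, should set C8 and C9.

Step 16
Reactants: 24 8,9-epoxide of 23 (oxirane oxygen on the face of O-6 and O-10); 25 angelic acid ((Z)-2-methylbut-2-enoic acid), one equivalent for each of the two esters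
Product: 27 6,10-di-O-angeloyl derivative of 24 (the 2-O-silyl ether of the target), via mixed anhydride 26 (not isolated)
Conditions: 25 (6 equiv), 2,4,6-Cl3C6H2COCl (6 equiv), Et3N, toluene, rt; then 24, 80 °C
Reagents that add atoms: angelic acid 25, the second equivalent, C/C=C(/C)C(=O)O
Why: Yamaguchi esterification in which two equivalents of the preformed mixed anhydride, used in excess and without a nucleophilic catalyst so that the Z geometry is kept, should acylate both secondary hydroxyls (O-6 and O-10) while the tertiary C4 hydroxyl stays free.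

Step 17
Reactants: 27 6,10-di-O-angeloyl derivative of 24 (the 2-O-silyl ether of the target)
Product: 28 target CNP0265715.2
Conditions: HF·pyridine, pyridine, THF, 0 °C → rt
Reagents that add atoms: none
Why: Buffered acidic fluoride cleaves the Si–O bond at O-2 without base-induced acyl migration from O-10 and without opening the oxirane.

Compound list
1 | acrolein (prop-2-enal) | C=CC=O | starting material
2 | ethynyltrimethylsilane | C#C[Si](C)(C)C | starting material
3 | methyl[(trimethylsilyl)ethynyl]zinc | C[Zn]C#C[Si](C)(C)C | intermediate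
4 | (3S)-5-(trimethylsilyl)pent-1-en-4-yn-3-ol | C=C[C@H](O)C#C[Si](C)(C)C | intermediate
5 | (3S)-pent-1-en-4-yn-3-ol | C=C[C@H](O)C#C | intermediate
6 | bromomagnesium (1Z,3S)-1-(bromomagnesio)-2-methylpenta-1,4-dien-3-olate | C=C[C@H](O[Mg]Br)/C(C)=C\[Mg]Br | intermediate
7 | (1Z,3S)-1-iodo-2-methylpenta-1,4-dien-3-ol | C=C[C@H](O)/C(C)=C\I | intermediate
8 | triethyl{[(1Z,3S)-1-iodo-2-methylpenta-1,4-dien-3-yl]oxy}silane | C=C[C@H](O[Si](CC)(CC)CC)/C(C)=C\I | intermediate
9 | [(1Z,3S)-2-methyl-3-(triethylsilyloxy)penta-1,4-dien-1-yl]lithium | C=C[C@H](O[Si](CC)(CC)CC)/C(C)=C\[Li] | intermediate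
10 | lithium (1Z,3S)-2-methyl-3-(triethylsilyloxy)penta-1,4-dien-1-olate | C=C[C@H](O[Si](CC)(CC)CC)/C(C)=C\O[Li] | intermediate
11 | tert-butyldimethyl{[(1Z,3S)-2-methyl-3-(triethylsilyloxy)penta-1,4-dien-1-yl]oxy}silane | C=C[C@H](O[Si](CC)(CC)CC)/C(C)=C\O[Si](C)(C)C(C)(C)C | intermediate
12 | (2R)-but-3-yn-2-ol | C[C@@H](O)C#C | starting material
13 | 3-bromo-2-methylprop-1-ene | C=C(C)CBr | starting material
14 | (2R)-6-methylhept-6-en-3-yn-2-ol | C[C@@H](O)C#CCC(C)=C | intermediate
15 | (2R,3E)-6-methylhepta-3,6-dien-2-ol | C[C@@H](O)/C=C/CC(C)=C | intermediate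
16 | (1R)-1-[(2R,3R)-3-(2-methylprop-2-en-1-yl)oxiran-2-yl]ethan-1-ol | C[C@@H](O)[C@H]1O[C@@H]1CC(C)=C | intermediate
17 | 1-[(2S,3R)-3-(2-methylprop-2-en-1-yl)oxiran-2-yl]ethan-1-one | CC(=O)[C@H]1O[C@@H]1CC(C)=C | intermediate
18 | lithium 1-[(2S,3R)-3-(2-methylprop-2-en-1-yl)oxiran-2-yl]ethen-1-olate | C=C(O[Li])[C@H]1O[C@@H]1CC(C)=C | intermediate
19 | triethyl({1-[(2S,3R)-3-(2-methylprop-2-en-1-yl)oxiran-2-yl]ethenyl}oxy)silane | C=C(O[Si](CC)(CC)CC)[C@H]1O[C@@H]1CC(C)=C | intermediate
20 | (2R,3R,4S)-4-(tert-butyldimethylsilyloxy)-3-methyl-2-[(1R)-3-methyl-1-(triethylsilyloxy)but-3-en-1-yl]-3-[(1S)-1-(triethylsilyloxy)prop-2-en-1-yl]cyclopentan-1-one | C=C(C)C[C@@H](O[Si](CC)(CC)CC)[C@@H]1C(=O)C[C@H](O[Si](C)(C)C(C)(C)C)[C@]1(C)[C@@H](O[Si](CC)(CC)CC)C=C | intermediate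
21 | (1S,2R,3R,4S)-4-(tert-butyldimethylsilyloxy)-3-methyl-2-[(1R)-3-methyl-1-(triethylsilyloxy)but-3-en-1-yl]-1-(propan-2-yl)-3-[(1S)-1-(triethylsilyloxy)prop-2-en-1-yl]cyclopentan-1-ol | C=C(C)C[C@@H](O[Si](CC)(CC)CC)[C@@H]1[C@@](O)(C(C)C)C[C@H](O[Si](C)(C)C(C)(C)C)[C@]1(C)[C@@H](O[Si](CC)(CC)CC)C=C | intermediate
22 | triol: 21 with both triethylsilyl groups replaced by H (free OH at C4, C6 and C10; silyl ether at O-2) | C=C(C)C[C@@H](O)[C@@H]1[C@@](O)(C(C)C)C[C@H](O[Si](C)(C)C(C)(C)C)[C@]1(C)[C@@H](O)C=C | intermediate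
23 | 2-(tert-butyldimethylsilyloxy)dauc-8-ene-4,6,10-triol, cis-fused (1-methyl, H-5, 4-isopropyl, O-6 and O-10 on one face; O-2 and 4-OH on the other) | O[C@@H]1CC(C)=C[C@H](O)[C@@]2(C)[C@@H](O[Si](C)(C)C(C)(C)C)C[C@](O)(C(C)C)[C@@H]12 | intermediate
24 | 8,9-epoxide of 23, oxirane oxygen on the face of O-6 and O-10 | O[C@@H]1C[C@]2(C)O[C@@H]2[C@H](O)[C@@]2(C)[C@@H](O[Si](C)(C)C(C)(C)C)C[C@](O)(C(C)C)[C@@H]12 | intermediate
25 | angelic acid, (Z)-2-methylbut-2-enoic acid | C/C=C(/C)C(=O)O | starting material
26 | (Z)-2-methylbut-2-enoic 2,4,6-trichlorobenzoic anhydride | C/C=C(/C)C(=O)OC(=O)c1c(Cl)cc(Cl)cc1Cl | intermediate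
27 | 6,10-di-O-angeloyl derivative of 24 (2-O-tert-butyldimethylsilyl ether of the target) | C/C=C(/C)C(=O)O[C@@H]1C[C@]2(C)O[C@@H]2[C@H](OC(=O)/C(C)=C\C)[C@@]2(C)[C@@H](O[Si](C)(C)C(C)(C)C)C[C@](O)(C(C)C)[C@@H]12 | intermediate
28 | CNP0265715.2: 6,10-di-O-angeloyl-8,9-epoxy-cis-daucane-2,4,6,10-tetrol | C/C=C(/C)C(=O)O[C@@H]1C[C@]2(C)O[C@@H]2[C@H](OC(=O)/C(C)=C\C)[C@@]2(C)[C@@H](O)C[C@](O)(C(C)C)[C@@H]12 | target

Total steps: 17. Longest linear sequence: 12 (steps 1–5 or 6–10, then 11–17).

Steps most likely to fail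

1. Step 11. The bimolecular C1–C5 bond formation may be outrun by ionisation of the allylic silyl ether of 11, by protodesilylation of either enol silane, or by capture of the activated oxirane by the methallyl alkene of 19. The facial selectivity at C1 may also be poor. The fallback uses known reactions and makes the two bonds in separate operations, setting out from 17 and 11 and returning at 20. MgBr2·OEt2 opens 17 at the carbon next to the carbonyl to the bromohydrin (3R,4R)-3-bromo-4-hydroxy-6-methylhept-6-en-2-one F1. Et3SiOTf and 2,6-lutidine convert it into (3R,4R)-3-bromo-6-methyl-4-(triethylsilyloxy)hept-6-en-2-one F2. Visible-light photoredox alkylation of 11 with F2 (Ir(ppy)3, blue light, Na2HPO4, MeCN) should follow: the α-keto radical adds to C1, and the α-silyloxy radical is oxidised and loses silicon. This should give the keto aldehyde (4R)-3-acetyl-2,6-dimethyl-4-(triethylsilyloxy)-2-[(1S)-1-(triethylsilyloxy)prop-2-en-1-yl]hept-6-enal F3. LiN(SiMe3)2 at −78 °C then closes C2–C3 by intramolecular aldol addition of the methyl ketone enolate to the non-enolisable aldehyde, giving the hydroxy ketone F4 (20 with free OH at C2), and t-BuMe2SiOTf with 2,6-lutidine returns to 20. In this sequence C5 and C2 are no longer set by the oxirane and the alkene geometry, so isomers at these centres would have to be separated.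

2. Step 5. The triethylsilyl group may shift from O-10 to the cis vinyl carbanion (1,4-silyl migration) before oxygenation, and the β-silyloxy enolate may lose silanolate before it is silylated. The fallback avoids a vinyl anion, setting out from 8 and returning at 11. Borylation with B2pin2 (PdCl2(dppf), KOPh, toluene) with retention gives 2-[(1Z,3S)-2-methyl-3-(triethylsilyloxy)penta-1,4-dien-1-yl]-4,4,5,5-tetramethyl-1,3,2-dioxaborolane F5. Oxidation with NaBO3 gives (3S)-2-methyl-3-(triethylsilyloxy)pent-4-enal F6 (both C2 epimers). Soft enolisation (t-BuMe2SiOTf, Et3N, CH2Cl2) gives 11 together with its E isomer, which is separated, hydrolysed back to F6 and recycled.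

3. Step 16. Acylation of the neopentyl C10 hydroxyl beside the oxirane may be slow, so that a monoester builds up, and the angeloyl group may isomerise to the E (tigloyl) isomer on prolonged heating. The fallback builds the Z alkene after esterification, setting out from 24 and returning at 27. Both secondary hydroxyls are esterified with 2-[bis(2,2,2-trifluoroethoxy)phosphoryl]propanoic acid (DCC, DMAP) to the 6,10-bis{2-[bis(2,2,2-trifluoroethoxy)phosphoryl]propanoate} of 24 F7. A Z-selective Horner–Wadsworth–Emmons reaction under Still–Gennari conditions (KN(SiMe3)2, 18-crown-6, acetaldehyde, THF, −78 °C) then turns both esters into (Z)-2-methylbut-2-enoates.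

Further compounds
F1 | step 11 | (3R,4R)-3-bromo-4-hydroxy-6-methylhept-6-en-2-one | CC(=O)[C@H](Br)[C@H](O)CC(C)=C
F2 | step 11 | (3R,4R)-3-bromo-6-methyl-4-(triethylsilyloxy)hept-6-en-2-one | CC(=O)[C@H](Br)[C@H](O[Si](CC)(CC)CC)CC(C)=C
F3 | step 11 | (4R)-3-acetyl-2,6-dimethyl-4-(triethylsilyloxy)-2-[(1S)-1-(triethylsilyloxy)prop-2-en-1-yl]hept-6-enal, C2 and C3 configured as C1 and C5 of 20 | C=C(C)C[C@@H](O[Si](CC)(CC)CC)[C@H](C(C)=O)[C@](C)(C=O)[C@@H](O[Si](CC)(CC)CC)C=C
F4 | step 11 | hydroxy ketone, 20 with free OH at C2 | C=C(C)C[C@@H](O[Si](CC)(CC)CC)[C@@H]1C(=O)C[C@H](O)[C@]1(C)[C@@H](O[Si](CC)(CC)CC)C=C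
F5 | step 5 | 2-[(1Z,3S)-2-methyl-3-(triethylsilyloxy)penta-1,4-dien-1-yl]-4,4,5,5-tetramethyl-1,3,2-dioxaborolane | C=C[C@H](O[Si](CC)(CC)CC)/C(C)=C\B1OC(C)(C)C(C)(C)O1
F6 | step 5 | (3S)-2-methyl-3-(triethylsilyloxy)pent-4-enal, both C2 epimers | C=C[C@H](O[Si](CC)(CC)CC)C(C)C=O
F7 | step 16 | 6,10-bis{2-[bis(2,2,2-trifluoroethoxy)phosphoryl]propanoate} of 24 | CC(P(=O)(OCC(F)(F)F)OCC(F)(F)F)C(=O)O[C@@H]1C[C@]2(C)O[C@@H]2[C@H](OC(=O)C(C)P(=O)(OCC(F)(F)F)OCC(F)(F)F)[C@@]2(C)[C@@H](O[Si](C)(C)C(C)(C)C)C[C@](O)(C(C)C)[C@@H]12
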